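Millimolar per minute is the unit I reckon this flask in, since the question is how fast solid substrate passes through the solution into ring.

    starting material → ring (k1 = 0.061 s⁻¹)
    starting material + starting material ⇌ open dimer (K2 = 0.22 M⁻¹, k2 = 0.41 M⁻¹ s⁻¹)
    solid substrate ⇌ starting material, rate k3*(cs3 - [starting material]) while solid is left; crystals form when [starting material] > cs3 (cs3 = 31 mM, k3 = 0.0069 s⁻¹)

solid substrate 0.47 M; time 30 min

- how much ring there is at 30 min, in percent of the solid substrate charged
- concentration of starting material in solution at 30 min, in percent of saturation

1. In one extreme the solution stays saturated and ring closure is the brake, which gives 113 mM min⁻¹.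

2. In the other extreme the solution stays empty and dissolution is the brake, which gives 12.8 mM min⁻¹, slower than the first, so I expect dissolution to be the rate-limiting step.

3. The real flask lies below both, with dissolved starting material at a steady level S (a quasi-steady state) where inflow and closure cross: 10.2% of saturation, reached after a lag of about 14.7 s. I set the open dimer aside, because its equilibrium level of 0.00218 mM lies far below S.

4. At that level the feed F, the rate of ring formation, is 11.5 mM min⁻¹, and I carry the emptying time T, the charge divided by F, which is 40.8 min. This is later than the run's end, so I expect solid to remain at that end, and I reckon the ring share as the time after the lag over T, 73.0%.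

The forecast gives 73% and 10.16%, on the ground that “the solid dissolves slowly and the ring closes fast”.

The flask gives 73.0% of ring and 10.2% of saturation. Starting material is made and used at a ratio of 1.00 at 30.0 min, with 26.3% still solid. T lies 10.8 min beyond that reading, and at 60.0 min, past T, ring stands at 100%.

For the neighbour flask with 0.80 M of solid substrate I keep the same F, so I reckon T as 69.4 min and the share as 42.9%. Its simulated ring is 42.9%.

The numbers of this flask are made up; the result is computed.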